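The target is a linear pentamer: filicinic acid rings A and E, butyrylphloroglucinol rings B, C and D, and four CH2 bridges. The plan opens the central ring C between its butyryl-bearing carbon and a neighbouring C–OH carbon. Because ring C is hexasubstituted with alternating oxygen and carbon substituents, its six carbons map onto C1–C6 of a 3,5,7-trioxodecanoate whose C2 and C4 already carry the two inner bridge carbons; one intramolecular Claisen condensation of C6 onto the C1 ester closes and aromatises this most crowded ring. The precursor is methyl 3,5,7-trioxo-2,4-bis(2,4,6-trimethoxybenzyl)decanoate, a tautomer mixture built from dimethyl 3-oxoglutarate, 2,4,6-trimethoxybenzaldehyde and pentan-2-one.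

Key step: step 4

Remark 1: 1-(2,4,6-trihydroxyphenyl)butan-1-one, the starting material of step 8, is taken as a catalogue compound; all polycarbonyl compounds are tautomer mixtures and are written in one form.
Remark 2: the outer rings are acylated while still methyl ethers and deprotected only afterwards, so that every ring of each diarylmethane carries an acyl group before BBr3 and HBr are present.

Step 1
Reactants: 1 2,4,6-trimethoxybenzaldehyde (2.2 equiv); 2 dimethyl 3-oxopentanedioate (dimethyl 3-oxoglutarate)
Product: 3 dimethyl 3-oxo-2,4-bis[(2,4,6-trimethoxyphenyl)methylidene]pentanedioate (alkene isomer mixture, used crude)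
Conditions: piperidine (0.2 equiv), AcOH (0.2 equiv), toluene, reflux, Dean–Stark
Reagents that add atoms: none
Why: Double Knoevenagel condensation at the two doubly activated CH2 groups with azeotropic removal of water; the donor-rich aryl groups make each arylidene a weak Michael acceptor, and the alkene geometry is of no account because step 2 saturates both double bonds.

Step 2
Reactants: 3 dimethyl 3-oxo-2,4-bis[(2,4,6-trimethoxyphenyl)methylidene]pentanedioate
Product: 4 dimethyl 3-oxo-2,4-bis(2,4,6-trimethoxybenzyl)pentanedioate (meso and racemic diastereomers plus enol)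
Conditions: H2 (3 bar), 10% Pd/C, EtOAc, rt
Reagents that add atoms: none
Why: Catalytic hydrogenation of the electron-poor trisubstituted alkenes leaves aryl methyl ethers, esters and the ketone untouched, and the two new sp3 centres are epimerisable α-carbons that are erased in step 4, so no stereocontrol is needed.

Step 3
Reactants: 4 dimethyl 3-oxo-2,4-bis(2,4,6-trimethoxybenzyl)pentanedioate; 5 pentan-2-one (3.5 equiv)
Product: 8 methyl 3,5,7-trioxo-2,4-bis(2,4,6-trimethoxybenzyl)decanoate (diastereomer and enol mixture, used without chromatography), via monolithium enolate of the keto diester 6 (not isolated), via lithium pent-1-en-2-olate 7 (not isolated)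
Conditions: i) 5, LiN(iPr)2 (3.5 equiv), THF, −78 °C; ii) 4 pre-treated with LiN(iPr)2 (1.05 equiv), THF, −78 °C, added by cannula, −78 → 0 °C; iii) AcOH, −78 °C, pH 5 buffer work-up
Reagents that add atoms: none
Why: Crossed Claisen acylation of a kinetic methyl-ketone lithium enolate by the salt of a β-keto ester, a known way of extending polyketo chains: preforming enolate 6 keeps 4 from protonating 7 and leaves the non-conjugated ester as the electrophile, and the β-diketonate formed takes a further proton from 7, which shields the remaining, now conjugated, ester from a second acylation.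

Step 4
Reactants: 8 methyl 3,5,7-trioxo-2,4-bis(2,4,6-trimethoxybenzyl)decanoate
Product: 10 1-[2,4,6-trihydroxy-3,5-bis(2,4,6-trimethoxybenzyl)phenyl]butan-1-one, via cyclohexane-1,3,5-trione tautomer 9 (not isolated)
Conditions: Mg(OMe)2 (5 equiv), MeOH, reflux, Ar; then cold 1 M HCl to pH 3
Reagents that add atoms: none
Why: Mg(OMe)2 turns 8 into a magnesium-chelated polyenolate in which C6, flanked by the C5 and C7 carbonyls, attacks the C1 ester carbonyl; loss of methoxide gives the 2-acylcyclohexane-1,3,5-trione 9, which enolises three times to the aromatic ring (ring C of the target). The closest known reaction type is the biomimetic Claisen cyclisation of 3,5,7-triketo esters, and of the 4-hydroxy-2-pyrones derived from them, to acylphloroglucinols under magnesium methoxide. The ring closes in the 6-exo-trig mode, the enolate carbon adding to a carbonyl whose C=O bond lies outside the new ring. No stereocentre is created, and the labile C2 and C4 centres of 8 become sp2 ring carbons, so the diastereomer mixture converges on one product. The step needs C-acylation at C6 in preference to O-acylation (pyrone) and to aldol closure of C2 onto C7 (resorcylate): chelation by divalent magnesium folds the chain and favours attack through carbon, pyrone formation is reversed by methanolysis under the same conditions, and the benzyl group at C2 makes the aldol adduct a quaternary centre that cannot dehydrate to an arene, so only the Claisen pathway should end in an irreversible aromatisation.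

Step 5
Reactants: 10 1-[2,4,6-trihydroxy-3,5-bis(2,4,6-trimethoxybenzyl)phenyl]butan-1-one
Product: 11 1-{3,5-bis[(3-butanoyl-2,4,6-trimethoxyphenyl)methyl]-2,4,6-trihydroxyphenyl}butan-1-one
Conditions: PrCOCl (2.3 equiv), AlCl3 (7 equiv), CH2Cl2, −20 → 0 °C; ice, 1 M HCl
Reagents that add atoms: butanoyl chloride, CCCC(=O)Cl
Why: Friedel–Crafts acylation of the two trimethoxyphenyl rings, each at one of its two equivalent positions (ortho, ortho and para to methoxy); the first acyl group deactivates its ring against a second, and ring C, fully substituted and held as an aluminium chelate, offers no carbon site.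

Step 6
Reactants: 11 1-{3,5-bis[(3-butanoyl-2,4,6-trimethoxyphenyl)methyl]-2,4,6-trihydroxyphenyl}butan-1-one
Product: 12 1-{3,5-bis[(3-butanoyl-2,4,6-trihydroxyphenyl)methyl]-2,4,6-trihydroxyphenyl}butan-1-one (rings B, C and D joined, one free CH on each of rings B and D)
Conditions: BBr3 (15 equiv), CH2Cl2, −78 °C → rt; MeOH, then H2O, 0 °C; Ar throughout
Reagents that add atoms: none
Why: Lewis acid cleavage of all six aryl methyl ethers with BBr3, helped by chelation to the ortho ketones; every ring now bears an acyl group, which disfavours ipso-protonation, so the diarylmethane bridges should survive the HBr formed.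

Step 7
Reactants: 12 1-{3,5-bis[(3-butanoyl-2,4,6-trihydroxyphenyl)methyl]-2,4,6-trihydroxyphenyl}butan-1-one
Product: 13 1-{3,5-bis[(3-butanoyl-5-[(dimethylamino)methyl]-2,4,6-trihydroxyphenyl)methyl]-2,4,6-trihydroxyphenyl}butan-1-one (bis-Mannich base, collected as the precipitated zwitterion)
Conditions: CH2(NMe2)2 (2.5 equiv), 1,4-dioxane, rt, Ar
Reagents that add atoms: N,N,N',N'-tetramethylmethanediamine, CN(C)CN(C)C
Why: Mannich aminomethylation of the one free position on each of rings B and D by the iminium ion that the acidic phenol releases from the aminal; afterwards no nucleophilic aryl CH is left, so the core cannot condense with itself.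

Step 8
Reactants: 14 1-(2,4,6-trihydroxyphenyl)butan-1-one
Product: 15 2-butanoyl-3,5-dihydroxy-4,4-dimethylcyclohexa-2,5-dien-1-one (butyrylfilicinic acid)
Conditions: NaOMe (3.2 equiv), MeI (2.2 equiv), MeOH, 0 °C → rt; 1 M HCl; chromatography
Reagents that add atoms: iodomethane, CI
Why: Dearomatising geminal C-methylation of the acylphloroglucinol polyanion, the classical entry to acylfilicinic acids; the quaternary carbon carries two like groups, so no stereocentre arises, and under- and over-methylated congeners are removed by chromatography.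

Step 9
Reactants: 13 bis-Mannich base of the B–C–D core; 15 butyrylfilicinic acid (5 equiv)
Product: 16 CNP0188003.0 (target; no stereocentres)
Conditions: 1,4-dioxane, 80 °C, Ar; then 0.5 M HCl wash; Sephadex LH-20
Reagents that add atoms: none
Why: Each phenolic Mannich base, protonated by the acidic triketone 15, loses dimethylamine to an ortho-quinone methide that is trapped in a Michael addition by C6 of 15, its only enolic CH; since the core has no free aryl position, only the two wanted bridges to rings A and E can form.

Compound list
1 | 2,4,6-trimethoxybenzaldehyde | COc1cc(OC)c(C=O)c(OC)c1 | starting material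
2 | dimethyl 3-oxopentanedioate (dimethyl 3-oxoglutarate) | COC(=O)CC(=O)CC(=O)OC | starting material
3 | dimethyl 3-oxo-2,4-bis[(2,4,6-trimethoxyphenyl)methylidene]pentanedioate, alkene isomer mixture | COC(=O)C(=Cc1c(OC)cc(OC)cc1OC)C(=O)C(=Cc1c(OC)cc(OC)cc1OC)C(=O)OC | intermediate
4 | dimethyl 3-oxo-2,4-bis(2,4,6-trimethoxybenzyl)pentanedioate, diastereomer mixture | COC(=O)C(Cc1c(OC)cc(OC)cc1OC)C(=O)C(Cc1c(OC)cc(OC)cc1OC)C(=O)OC | intermediate
5 | pentan-2-one | CCCC(C)=O | starting material
6 | monolithium enolate of 4 | COC(=O)C(Cc1c(OC)cc(OC)cc1OC)=C([O-])C(Cc1c(OC)cc(OC)cc1OC)C(=O)OC.[Li+] | intermediate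
7 | lithium pent-1-en-2-olate | [Li+].[O-]C(=C)CCC | intermediate
8 | methyl 3,5,7-trioxo-2,4-bis(2,4,6-trimethoxybenzyl)decanoate, diastereomer and enol mixture | CCCC(=O)CC(=O)C(Cc1c(OC)cc(OC)cc1OC)C(=O)C(Cc1c(OC)cc(OC)cc1OC)C(=O)OC | intermediate
9 | 2-butanoyl-4,6-bis(2,4,6-trimethoxybenzyl)cyclohexane-1,3,5-trione (non-aromatic tautomer of 10, labile centres unassigned) | CCCC(=O)C1C(=O)C(Cc2c(OC)cc(OC)cc2OC)C(=O)C(Cc2c(OC)cc(OC)cc2OC)C1=O | intermediate
10 | 1-[2,4,6-trihydroxy-3,5-bis(2,4,6-trimethoxybenzyl)phenyl]butan-1-one | CCCC(=O)c1c(O)c(Cc2c(OC)cc(OC)cc2OC)c(O)c(Cc2c(OC)cc(OC)cc2OC)c1O | intermediate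
11 | 1-{3,5-bis[(3-butanoyl-2,4,6-trimethoxyphenyl)methyl]-2,4,6-trihydroxyphenyl}butan-1-one | CCCC(=O)c1c(O)c(Cc2c(OC)cc(OC)c(C(=O)CCC)c2OC)c(O)c(Cc2c(OC)cc(OC)c(C(=O)CCC)c2OC)c1O | intermediate
12 | 1-{3,5-bis[(3-butanoyl-2,4,6-trihydroxyphenyl)methyl]-2,4,6-trihydroxyphenyl}butan-1-one | CCCC(=O)c1c(O)c(Cc2c(O)cc(O)c(C(=O)CCC)c2O)c(O)c(Cc2c(O)cc(O)c(C(=O)CCC)c2O)c1O | intermediate
13 | 1-{3,5-bis[(3-butanoyl-5-[(dimethylamino)methyl]-2,4,6-trihydroxyphenyl)methyl]-2,4,6-trihydroxyphenyl}butan-1-one | CCCC(=O)c1c(O)c(Cc2c(O)c(CN(C)C)c(O)c(C(=O)CCC)c2O)c(O)c(Cc2c(O)c(CN(C)C)c(O)c(C(=O)CCC)c2O)c1O | intermediate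
14 | 1-(2,4,6-trihydroxyphenyl)butan-1-one | CCCC(=O)c1c(O)cc(O)cc1O | starting material
15 | 2-butanoyl-3,5-dihydroxy-4,4-dimethylcyclohexa-2,5-dien-1-one (butyrylfilicinic acid) | CCCC(=O)C1=C(O)C(C)(C)C(O)=CC1=O | intermediate
16 | CNP0188003.0: rings A and E butyrylfilicinic acid dienones, rings B, C and D butyrylphloroglucinols, four CH2 bridges, achiral | CCCC(=O)C1=C(O)C(C)(C)C(O)=C(Cc2c(O)c(Cc3c(O)c(Cc4c(O)c(CC5=C(O)C(C)(C)C(O)=C(C(=O)CCC)C5=O)c(O)c(C(=O)CCC)c4O)c(O)c(C(=O)CCC)c3O)c(O)c(C(=O)CCC)c2O)C1=O | target

Total step count: 9. Longest linear sequence: 8 (steps 1 to 7 and 9; step 8 is a one-step side branch).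

Steps most likely to fail

Step 4. Lactonisation to the pyrone, or methoxide-induced retro-Claisen cleavage at the α-substituted β-dicarbonyl units, may consume the chain before C6 reaches the hindered ester. The fallback sets out from 1 and 14 and comes back at 10, giving up the ring synthesis for a substitution on a preformed ring. Reduction of 1 (NaBH4, MeOH, 0 °C) would give (2,4,6-trimethoxyphenyl)methanol F4. Acid-catalysed double Friedel–Crafts benzylation of 14 at its two free ring positions with F4 (2.1 equiv, TsOH cat., MeCN, rt) would then deliver 10, the stabilised benzylic cation being captured by the phloroglucinol ring.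

Step 3. Proton transfer from the C4–H of enolate 6 to enolate 7 may outrun acylation and return both partners unchanged, and the minor internal enolate of 5 may be acylated in its place. The fallback sets out from 4 and comes back at 8, forming the C4–C5 bond instead of C5–C6.
- Krapcho mono-dealkoxycarbonylation of 4 (LiCl, wet DMSO, 130 °C, stopped short of full conversion) would give methyl 3-oxo-2-(2,4,6-trimethoxybenzyl)-5-(2,4,6-trimethoxyphenyl)pentanoate F1.
- The acyl donor methyl 2-(2-propyl-1,3-dioxolan-2-yl)acetate F2 would be made from methyl 3-oxohexanoate and ethylene glycol (TsOH, toluene, Dean–Stark); it has no acidic 1,3-dicarbonyl proton.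
- The α,γ-dianion of F1 (LiN(iPr)2, 2.2 equiv, THF, −78 → 0 °C) would be acylated at its γ-carbon by F2, a Claisen acylation of a β-keto ester dianion, to give methyl 3,5-dioxo-6-(2-propyl-1,3-dioxolan-2-yl)-2,4-bis(2,4,6-trimethoxybenzyl)hexanoate F3.
- Brief acetal hydrolysis (PPTS, acetone–H2O, 40 °C) would release 8.

Step 9. The double coupling may stop after one arm, and the liberated amine may promote reversible cleavage and recombination of methylene bridges, leading to scrambled oligomers. The fallback sets out from 15 (with 12) and comes back at 16, with the polarity of the coupling reversed. Aminomethylation of 15 with CH2(NMe2)2 (dioxane, rt) would give 2-butanoyl-6-[(dimethylamino)methyl]-3,5-dihydroxy-4,4-dimethylcyclohexa-2,5-dien-1-one F5. Heating F5 (2.2 equiv) with 12 in dioxane containing AcOH would generate the exocyclic methylene triketone by amine loss, which the free position of rings B and D attacks in a Michael-type aromatic substitution.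

Further compounds
F1 | step 3 | methyl 3-oxo-2-(2,4,6-trimethoxybenzyl)-5-(2,4,6-trimethoxyphenyl)pentanoate | COC(=O)C(Cc1c(OC)cc(OC)cc1OC)C(=O)CCc1c(OC)cc(OC)cc1OC
F2 | step 3 | methyl 2-(2-propyl-1,3-dioxolan-2-yl)acetate | CCCC1(CC(=O)OC)OCCO1
F3 | step 3 | methyl 3,5-dioxo-6-(2-propyl-1,3-dioxolan-2-yl)-2,4-bis(2,4,6-trimethoxybenzyl)hexanoate | CCCC1(CC(=O)C(Cc2c(OC)cc(OC)cc2OC)C(=O)C(Cc2c(OC)cc(OC)cc2OC)C(=O)OC)OCCO1
F4 | step 4 | (2,4,6-trimethoxyphenyl)methanol | COc1cc(OC)c(CO)c(OC)c1
F5 | step 9 | 2-butanoyl-6-[(dimethylamino)methyl]-3,5-dihydroxy-4,4-dimethylcyclohexa-2,5-dien-1-one | CCCC(=O)C1=C(O)C(C)(C)C(O)=C(CN(C)C)C1=O
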